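**Retrosynthetic overview**

- Ring C carries the ring B oxygen at C1 between the hydroxyls at C2 and C6, a hydrogen at C3, a hydroxyl at C4 and ring D at C5. This 1,3,5-oxygen pattern makes ring C the triple enol of a 2-aryloxy-4-arylcyclohexane-1,3,5-trione.
- That trione is opened at C1–C6 to an acyclic methyl 3,5-dioxohexanoate, in which C6 is the ester carbon, C5 the arylacetate carbon bearing ring D, C4 and C2 ketones, C3 a methylene and C1 an aryloxymethyl carbon.
- The chain is cut at C2–C3 into the dianion of an α-aryl acetoacetate (ring D, C3 to C6) and an aryloxyacetic Weinreb amide (rings A and B, C1 and C2).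
- The Weinreb amide comes from a Williamson alkylation of the ring A–B phenol, itself made by Ullmann mono-arylation of 5-methoxyresorcinol. The acetoacetate comes from the ring D arylacetic acid by esterification and C-acetylation.
- Rings A, B and D are bought as arenes; ring C is the only ring built and is closed last, before global demethylation.

Key step: step 6

Assumption: the target has no stereocentre and no stereogenic axis (ring D is symmetric about the biaryl bond), so the chiral open-chain and trione intermediates are carried as racemic, enolizable mixtures, and enolates or phenoxides formed by the stated bases are treated as ionized forms of the numbered compounds.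

**Route**

Step 1
Reactants: 1 5-methoxybenzene-1,3-diol (threefold excess); 2 1-bromo-3,5-dimethoxybenzene
Product: 3 3-(3,5-dimethoxyphenoxy)-5-methoxyphenol
Conditions: CuI (10 mol %), picolinic acid (20 mol %), K3PO4, DMSO, 90 °C
Reagents that add atoms: none
Why: Ullmann-type copper-catalysed O-arylation of a phenol by an unhindered aryl bromide, in which the excess of the symmetric diol should make mono-arylation the main course and leave one hydroxyl as the handle for step 2.

Step 2
Reactants: 3 3-(3,5-dimethoxyphenoxy)-5-methoxyphenol; 4 2-chloro-N-methoxy-N-methylacetamide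
Product: 5 2-[3-(3,5-dimethoxyphenoxy)-5-methoxyphenoxy]-N-methoxy-N-methylacetamide
Conditions: K2CO3, KI (10 mol %), acetone, 56 °C
Reagents that add atoms: none
Why: Williamson ether synthesis at an unhindered primary carbon activated by the neighbouring amide carbonyl and assisted by iodide exchange, which sets the later crowded ring C ether oxygen by SN2 before ring C exists.

Step 3
Reactants: 6 2-(2,4,6-trimethoxyphenyl)acetic acid
Product: 7 methyl 2-(2,4,6-trimethoxyphenyl)acetate
Conditions: MeI, K2CO3, DMF, 25 °C
Reagents that add atoms: iodomethane, CI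
Why: SN2 O-alkylation of the carboxylate, chosen over acid-catalysed esterification so that the electron-rich trimethoxyarene never meets strong acid.

Step 4
Reactants: 7 methyl 2-(2,4,6-trimethoxyphenyl)acetate
Product: 8 methyl 3-oxo-2-(2,4,6-trimethoxyphenyl)butanoate (racemic)
Conditions: LiN(SiMe3)2 (2.1 equiv), THF, −78 °C; AcCl, −78 to 0 °C; aq NH4Cl
Reagents that add atoms: acetyl chloride, CC(=O)Cl
Why: Claisen-type C-acylation of a preformed lithium ester enolate by an acid chloride, the second equivalent of amide base deprotonating the β-keto ester as it forms; the new stereocentre arises racemic, is enolizable and is erased in step 6.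

Step 5
Reactants: 8 methyl 3-oxo-2-(2,4,6-trimethoxyphenyl)butanoate (1.5 equiv); 5 2-[3-(3,5-dimethoxyphenoxy)-5-methoxyphenoxy]-N-methoxy-N-methylacetamide
Product: 10 methyl 6-[3-(3,5-dimethoxyphenoxy)-5-methoxyphenoxy]-3,5-dioxo-2-(2,4,6-trimethoxyphenyl)hexanoate, via lithium hemiaminal adduct 9 (not isolated)
Conditions: 8, LiN(i-Pr)2 (3.1 equiv), THF, −78 to 0 °C; then 5, −78 to 0 °C; aq NH4Cl, then dilute HCl to pH 4
Reagents that add atoms: none
Why: γ-Acylation of a β-keto ester dianion by a Weinreb amide (Weinreb ketone synthesis), in which the more basic terminal carbanion attacks and the chelated adduct 9 persists until the quench, so that neither over-addition nor proton transfer from the acidic diketone product can intervene; the stereocentres of 9 and 10 are racemic and of no consequence.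

Step 6
Reactants: 10 methyl 6-[3-(3,5-dimethoxyphenoxy)-5-methoxyphenoxy]-3,5-dioxo-2-(2,4,6-trimethoxyphenyl)hexanoate
Product: 12 3-[3-(3,5-dimethoxyphenoxy)-5-methoxyphenoxy]-2',4',6'-trimethoxy-[1,1'-biphenyl]-2,4,6-triol, via cyclohexane-1,3,5-trione 11 (not isolated)
Conditions: NaOMe (6 equiv), degassed MeOH, 65 °C, Ar; then 1 M HCl, 0 °C
Reagents that add atoms: none
Why: Excess methoxide holds 10 as its C3/C5 enolates, and fast proton exchange in methanol also populates the enolate at C1, which the C2 ketone and the aryloxy oxygen both acidify; this carbon adds to the ester carbonyl C6, methoxide leaves, and trione 11 tautomerizes at once to the phenoxide of 12, which takes the sequence out of equilibrium. The closest known reaction type is the intramolecular Claisen (Dieckmann-type) condensation by which 5-oxoalkanoates give cyclohexane-1,3-diones and by which 3,5-dioxo- and 3,5,7-trioxoalkanoates are folded to phloroglucinols in biomimetic polyketide chemistry. Ring C closes in a 6-(enolendo)-exo-trig mode, the C1=C2 enolate lying inside the new ring and the ester C=O outside it. No stereocentre is created, since C1 and C5 of 11 both become sp2 on aromatization. The step needs C- rather than O-acylation and a six-membered carbocycle: C1 is the only carbon that can reach C6 through a six-membered transition state (attack from C3 would give a four-membered ring), and the O-acylation product, a 4-hydroxy-2-pyrone, is reopened by methoxide whereas the aromatic triol is not.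

Step 7
Reactants: 12 3-[3-(3,5-dimethoxyphenoxy)-5-methoxyphenoxy]-2',4',6'-trimethoxy-[1,1'-biphenyl]-2,4,6-triol
Product: 13 3-[3-(3,5-dihydroxyphenoxy)-5-hydroxyphenoxy]-[1,1'-biphenyl]-2,2',4,4',6,6'-hexol (CNP0133338.0)
Conditions: BBr3 (15 equiv), CH2Cl2, −78 to 25 °C, Ar; then H2O, 0 °C
Reagents that add atoms: none
Why: Lewis acid-mediated cleavage of the six aryl methyl ethers (BBr3 demethylation) through O–B complexation and bromide attack on methyl, conditions to which the two diaryl ether bonds and the biaryl bond are inert.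

**Compound list**

1 | 5-methoxybenzene-1,3-diol | COc1cc(O)cc(O)c1 | starting material
2 | 1-bromo-3,5-dimethoxybenzene | COc1cc(Br)cc(OC)c1 | starting material
3 | 3-(3,5-dimethoxyphenoxy)-5-methoxyphenol | COc1cc(O)cc(Oc2cc(OC)cc(OC)c2)c1 | intermediate
4 | 2-chloro-N-methoxy-N-methylacetamide | CON(C)C(=O)CCl | starting material
5 | 2-[3-(3,5-dimethoxyphenoxy)-5-methoxyphenoxy]-N-methoxy-N-methylacetamide | CON(C)C(=O)COc1cc(OC)cc(Oc2cc(OC)cc(OC)c2)c1 | intermediate
6 | 2-(2,4,6-trimethoxyphenyl)acetic acid | O=C(O)Cc1c(OC)cc(OC)cc1OC | starting material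
7 | methyl 2-(2,4,6-trimethoxyphenyl)acetate | COC(=O)Cc1c(OC)cc(OC)cc1OC | intermediate
8 | methyl 3-oxo-2-(2,4,6-trimethoxyphenyl)butanoate (racemic, enolizable) | COC(=O)C(C(C)=O)c1c(OC)cc(OC)cc1OC | intermediate
9 | methyl 6-[3-(3,5-dimethoxyphenoxy)-5-methoxyphenoxy]-5-hydroxy-5-[methoxy(methyl)amino]-3-oxo-2-(2,4,6-trimethoxyphenyl)hexanoate (present as its lithium chelate, stereoisomer mixture, not isolated) | COC(=O)C(c1c(OC)cc(OC)cc1OC)C(=O)CC(O)(N(C)OC)COc1cc(OC)cc(Oc2cc(OC)cc(OC)c2)c1 | intermediate
10 | methyl 6-[3-(3,5-dimethoxyphenoxy)-5-methoxyphenoxy]-3,5-dioxo-2-(2,4,6-trimethoxyphenyl)hexanoate (racemic, keto–enol mixture) | COC(=O)C(c1c(OC)cc(OC)cc1OC)C(=O)CC(=O)COc1cc(OC)cc(Oc2cc(OC)cc(OC)c2)c1 | intermediate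
11 | 2-[3-(3,5-dimethoxyphenoxy)-5-methoxyphenoxy]-4-(2,4,6-trimethoxyphenyl)cyclohexane-1,3,5-trione (labile stereoisomer mixture, not isolated) | COc1cc(OC)cc(Oc2cc(OC)cc(OC3C(=O)CC(=O)C(c4c(OC)cc(OC)cc4OC)C3=O)c2)c1 | intermediate
12 | 3-[3-(3,5-dimethoxyphenoxy)-5-methoxyphenoxy]-2',4',6'-trimethoxy-[1,1'-biphenyl]-2,4,6-triol | COc1cc(OC)cc(Oc2cc(OC)cc(Oc3c(O)cc(O)c(-c4c(OC)cc(OC)cc4OC)c3O)c2)c1 | intermediate
13 | 3-[3-(3,5-dihydroxyphenoxy)-5-hydroxyphenoxy]-[1,1'-biphenyl]-2,2',4,4',6,6'-hexol (achiral) | Oc1cc(O)cc(Oc2cc(O)cc(Oc3c(O)cc(O)c(-c4c(O)cc(O)cc4O)c3O)c2)c1 | target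

**Step count**

Total: 7 steps. Longest linear sequence: 5 steps (6 → 7 → 8 → 10 → 12 → 13, and equally 1 → 3 → 5 → 10 → 12 → 13).

**Steps most likely to fail**

Step 6. The chain may stall as its doubly enolized C3/C5 anion, in which C1 is rarely deprotonated and the ester is a poor electrophile. Meanwhile methoxide may slowly cut the chain by retro-Claisen scission, and O-acylation may park material as the pyrone. The fallback gives up the ring closure and joins ready-made rings by aryl coupling, setting out from phenol 3. Classical Ullmann homocoupling of commercial 2-iodo-1,3,5-trimethoxybenzene (Cu powder, DMF, 150 °C) should give 2,2',4,4',6,6'-hexamethoxybiphenyl F1. Monobromination (N-bromosuccinimide, MeCN, 0 °C) should give 3-bromo-2,2',4,4',6,6'-hexamethoxybiphenyl F2. Ullmann ether coupling of F2 with 3 (CuI, N,N-dimethylglycine, Cs2CO3, dioxane, 110 °C) is slow for a bromide flanked by two methoxy groups but is the classical access to such ethers, and should give 3-[3-(3,5-dimethoxyphenoxy)-5-methoxyphenoxy]-2,2',4,4',6,6'-hexamethoxybiphenyl F3. BBr3 under the conditions of step 7 then cleaves all nine methyl ethers, and the route is rejoined at 13.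

Step 5. Proton transfer from the acidic OCH2 group of amide 5 to the strongly basic terminal carbanion may outrun addition and return both partners. The fallback replaces acylation by aldol addition and oxidation, setting out from 5 and 8. Reduction of 5 (LiAlH4, THF, −40 °C) should give 2-[3-(3,5-dimethoxyphenoxy)-5-methoxyphenoxy]acetaldehyde F4, a far faster electrophile than the amide. The dianion of 8 (LiN(i-Pr)2, THF, −78 °C) should add to it at the terminal carbon to give methyl 6-[3-(3,5-dimethoxyphenoxy)-5-methoxyphenoxy]-5-hydroxy-3-oxo-2-(2,4,6-trimethoxyphenyl)hexanoate F5 as a stereoisomer mixture. Oxidation of the β-hydroxy ketone with 2-iodoxybenzoic acid (EtOAc, 75 °C) rejoins the route at 10.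

Step 7. Cleavage of six ethers on three rings may stop short once boron is tied up by the free hydroxyls, and the very polar, air-sensitive nonaphenol may be lost or oxidized on isolation. The fallback isolates through a derivative, setting out from 12. After the BBr3 cleavage and quench, the crude polyphenol is acetylated without purification (Ac2O, pyridine, 25 °C) to the nonaacetate of 13, F6. This is stable, can be chromatographed free of under-demethylated material, and is then cleaved by acid methanolysis (HCl in MeOH, 25 °C, Ar), rejoining the route at 13.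

**Further compounds**

F1 | step 6 | 2,2',4,4',6,6'-hexamethoxybiphenyl | COc1cc(OC)c(-c2c(OC)cc(OC)cc2OC)c(OC)c1
F2 | step 6 | 3-bromo-2,2',4,4',6,6'-hexamethoxybiphenyl | COc1cc(OC)c(-c2c(OC)cc(OC)c(Br)c2OC)c(OC)c1
F3 | step 6 | 3-[3-(3,5-dimethoxyphenoxy)-5-methoxyphenoxy]-2,2',4,4',6,6'-hexamethoxybiphenyl | COc1cc(OC)cc(Oc2cc(OC)cc(Oc3c(OC)cc(OC)c(-c4c(OC)cc(OC)cc4OC)c3OC)c2)c1
F4 | step 5 | 2-[3-(3,5-dimethoxyphenoxy)-5-methoxyphenoxy]acetaldehyde | O=CCOc1cc(OC)cc(Oc2cc(OC)cc(OC)c2)c1
F5 | step 5 | methyl 6-[3-(3,5-dimethoxyphenoxy)-5-methoxyphenoxy]-5-hydroxy-3-oxo-2-(2,4,6-trimethoxyphenyl)hexanoate (stereoisomer mixture) | COC(=O)C(c1c(OC)cc(OC)cc1OC)C(=O)CC(O)COc1cc(OC)cc(Oc2cc(OC)cc(OC)c2)c1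
F6 | step 7 | nonaacetate of 13 | CC(=O)Oc1cc(OC(C)=O)cc(Oc2cc(OC(C)=O)cc(Oc3c(OC(C)=O)cc(OC(C)=O)c(-c4c(OC(C)=O)cc(OC(C)=O)cc4OC(C)=O)c3OC(C)=O)c2)c1
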